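**Retrosynthetic overview**
- The aryl hydrogen sulfate on ring A is traced back to a phenol, the phenol to an aldehyde (Baeyer–Villiger), and the aldehyde is carried as a 1,3-dioxolane.
- The strategy rests on ring C: C1 carries the ether oxygen to ring B, the adjacent C2 carries iodine, and C4 (para to oxygen) carries bromine. Both bonds, C1–O and C2–I, are cut together to give a ring A–B phenoxide, 4-bromobenzyne and an iodine donor (C4F9I).
- The A–B ether comes from SNAr of symmetric 4,5-dibromocatechol on 3,5-dibromo-2-fluorobenzaldehyde; the third bromine of ring B is then placed ortho to the free OH.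
- No ring is built: rings A, B and C arrive intact from 2, 1 and 6 and are joined in the order A–B (step 1), then B–C together with C–I (step 6).

Key step: step 6

Remark: the target has no stereogenic element (the diaryl ether axes are not expected to be configurationally stable), so no stereocontrol is needed; it is delivered as the free hydrogen sulfate, as drawn.

**Route**

Step 1
Reactants: 1 4,5-dibromobenzene-1,2-diol (excess); 2 3,5-dibromo-2-fluorobenzaldehyde
Product: 3 3,5-dibromo-2-(4,5-dibromo-2-hydroxyphenoxy)benzaldehyde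
Conditions: 1 (2.5 equiv), K2CO3, DMF, 70 °C, Ar; dilute HCl work-up
Reagents that add atoms: none
Why: Nucleophilic aromatic substitution (addition–elimination) at the fluorine-bearing carbon, which is activated by the ortho formyl group, while both bromines are meta to it and inert; the symmetric diol in excess should give only mono-arylation.

Step 2
Reactants: 3 3,5-dibromo-2-(4,5-dibromo-2-hydroxyphenoxy)benzaldehyde
Product: 4 3,5-dibromo-2-(3,4,5-tribromo-2-hydroxyphenoxy)benzaldehyde
Conditions: Br2 (1.05 equiv), AcOH, 20 °C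
Reagents that add atoms: bromine, BrBr
Why: Electrophilic aromatic bromination; with the para position blocked, the one free position ortho to the phenol OH is far more activated than the position ortho to the aryl ether oxygen, and ring A is deactivated by CHO and two bromines.

Step 3
Reactants: 4 3,5-dibromo-2-(3,4,5-tribromo-2-hydroxyphenoxy)benzaldehyde
Product: 5 2,3,4-tribromo-6-[2,4-dibromo-6-(1,3-dioxolan-2-yl)phenoxy]phenol
Conditions: ethylene glycol (5 equiv), p-TsOH·H2O (cat.), toluene, reflux, Dean–Stark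
Reagents that add atoms: ethylene glycol, OCCO
Why: Acid-catalysed acetalisation with azeotropic removal of water; the electron-poor aldehyde acetalises readily and the phenol is untouched.

Step 4
Reactants: 6 5-bromo-2-iodophenol
Product: 7 (5-bromo-2-iodophenoxy)trimethylsilane
Conditions: HMDS, THF, reflux; concentrate in vacuo
Reagents that add atoms: hexamethyldisilazane, C[Si](C)(C)N[Si](C)(C)C
Why: O-Silylation of the phenol by the disilazane, driven by loss of ammonia.

Step 5
Reactants: 7 (5-bromo-2-iodophenoxy)trimethylsilane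
Product: 10 5-bromo-2-(trimethylsilyl)phenyl trifluoromethanesulfonate, via aryllithium 8 (not isolated), via lithium phenoxide 9 (not isolated)
Conditions: n-BuLi (1.05 equiv), THF, −100 → −78 °C; then Tf2O, −100 °C → rt
Reagents that add atoms: trifluoromethanesulfonic anhydride, O=S(=O)(C(F)(F)F)OS(=O)(=O)C(F)(F)F
Why: Iodine–lithium exchange is much faster than bromine–lithium exchange at low temperature, the ortho-lithio aryl silyl ether undergoes the anionic 1,3 O→C silyl shift (retro-Brook rearrangement) to the lithium phenoxide, and triflic anhydride O-triflates it.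

Step 6
Reactants: 5 2,3,4-tribromo-6-[2,4-dibromo-6-(1,3-dioxolan-2-yl)phenoxy]phenol; 10 5-bromo-2-(trimethylsilyl)phenyl trifluoromethanesulfonate; 11 nonafluoro-1-iodobutane
Product: 15 2-{3,5-dibromo-2-[3,4,5-tribromo-2-(4-bromo-2-iodophenoxy)phenoxy]phenyl}-1,3-dioxolane, via potassium phenoxide 12 (not isolated), via 4-bromobenzyne 13 (not isolated), via aryl anion 14 (not isolated)
Conditions: KH (1.0 equiv), DME, 0 °C; then 18-crown-6, KF (3 equiv), 11 (5 equiv), slow addition of 10 (1.5 equiv), DME, 0 °C → rt, dark, Ar sweep; preparative HPLC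
Reagents that add atoms: none
Why: Proposed new method: fluoride attacks silicon of 10 and triflate leaves to give 4-bromobenzyne 13; phenoxide 12 adds through oxygen to the aryne carbon para to bromine, and the aryl anion 14 (ortho to the new ether oxygen, meta to bromine) makes a halophilic attack on the iodine of 11 to form the C–I bond, the perfluorobutyl anion collapsing to volatile octafluorobut-1-ene and fluoride. The closest known reactions are the fluoride-mediated O-arylation of phenols by 2-silylaryl triflates and the three-component amino- and thio-halogenations of arynes that use a polyhalogenated halogen donor; the new element is the pairing of a phenoxide with an iodine donor. No ring is closed and no stereocentre is formed. The step needs oxygen para to bromine, which the inductive effect of bromine should favour only moderately by placing the charge on the nearer (meta) carbon, so the 5-bromo-2-iodophenoxy isomer has to be removed by preparative HPLC or crystallisation. It also needs iodine capture ahead of protonation, secured by the preformed phenoxide (no O–H), the aprotic medium and the excess of 11, and ahead of bromine abstraction from the polybromo rings, secured because the C–I bond of a perfluoroalkyl iodide is by far the better halogen donor. The dioxolane shields the aldehyde from 14, the anion is meta to bromine and cannot eliminate to a second aryne, and exclusion of light suppresses electron transfer between 12 and 11.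

Step 7
Reactants: 15 2-{3,5-dibromo-2-[3,4,5-tribromo-2-(4-bromo-2-iodophenoxy)phenoxy]phenyl}-1,3-dioxolane
Product: 16 3,5-dibromo-2-[3,4,5-tribromo-2-(4-bromo-2-iodophenoxy)phenoxy]benzaldehyde
Conditions: 2 M aq. HCl, THF, 50 °C
Reagents that add atoms: water, O
Why: Acid-catalysed acetal hydrolysis; the diaryl ethers and aryl halides are inert to aqueous acid.

Step 8
Reactants: 16 3,5-dibromo-2-[3,4,5-tribromo-2-(4-bromo-2-iodophenoxy)phenoxy]benzaldehyde
Product: 18 3,5-dibromo-2-[3,4,5-tribromo-2-(4-bromo-2-iodophenoxy)phenoxy]phenol, via aryl formate 17 (not isolated)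
Conditions: mCPBA (2.5 equiv), CH2Cl2, 40 °C, dark; aq. Na2SO3 wash; then MeOH, Et3N (cat.), rt
Reagents that add atoms: 3-chloroperbenzoic acid, O=C(OO)c1cccc(Cl)c1
Why: Baeyer–Villiger oxidation in which the ortho aryloxy oxygen raises the migratory aptitude of ring A in the Criegee adduct so that aryl migrates to give the formate, which is then methanolysed to the phenol; the sulfite wash should return any iodine(III) formed on ring C to the aryl iodide.

Step 9
Reactants: 18 3,5-dibromo-2-[3,4,5-tribromo-2-(4-bromo-2-iodophenoxy)phenoxy]phenol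
Product: 20 3,5-dibromo-2-[3,4,5-tribromo-2-(4-bromo-2-iodophenoxy)phenoxy]phenyl hydrogen sulfate (bromoiesol B sulfate), via pyridinium aryl sulfate 19 (not isolated)
Conditions: SO3·pyridine (5 equiv), pyridine, 50 °C; then Dowex 50W (H+ form), MeOH/H2O, 0 °C; lyophilise
Reagents that add atoms: sulfur trioxide–pyridine complex, [O-]S(=O)(=O)[n+]1ccccc1
Why: O-Sulfonation of the phenol by the sulfur trioxide–amine complex gives the pyridinium aryl sulfate, and cation exchange on a sulfonic acid resin in the cold should deliver the free hydrogen sulfate.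

**Compound list**
1 | 4,5-dibromobenzene-1,2-diol | Oc1cc(Br)c(Br)cc1O | starting material
2 | 3,5-dibromo-2-fluorobenzaldehyde | O=Cc1cc(Br)cc(Br)c1F | starting material
3 | 3,5-dibromo-2-(4,5-dibromo-2-hydroxyphenoxy)benzaldehyde | O=Cc1cc(Br)cc(Br)c1Oc1cc(Br)c(Br)cc1O | intermediate
4 | 3,5-dibromo-2-(3,4,5-tribromo-2-hydroxyphenoxy)benzaldehyde | O=Cc1cc(Br)cc(Br)c1Oc1cc(Br)c(Br)c(Br)c1O | intermediate
5 | 2,3,4-tribromo-6-[2,4-dibromo-6-(1,3-dioxolan-2-yl)phenoxy]phenol | O1CCOC1c2cc(Br)cc(Br)c2Oc2cc(Br)c(Br)c(Br)c2O | intermediate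
6 | 5-bromo-2-iodophenol | Oc1cc(Br)ccc1I | starting material
7 | (5-bromo-2-iodophenoxy)trimethylsilane | C[Si](C)(C)Oc1cc(Br)ccc1I | intermediate
8 | [4-bromo-2-(trimethylsilyloxy)phenyl]lithium | [Li]c1ccc(Br)cc1O[Si](C)(C)C | intermediate
9 | lithium 5-bromo-2-(trimethylsilyl)phenoxide | [Li+].[O-]c1cc(Br)ccc1[Si](C)(C)C | intermediate
10 | 5-bromo-2-(trimethylsilyl)phenyl trifluoromethanesulfonate | C[Si](C)(C)c1ccc(Br)cc1OS(=O)(=O)C(F)(F)F | intermediate
11 | nonafluoro-1-iodobutane | FC(F)(F)C(F)(F)C(F)(F)C(F)(F)I | starting material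
12 | potassium 2,3,4-tribromo-6-[2,4-dibromo-6-(1,3-dioxolan-2-yl)phenoxy]phenoxide | [K+].[O-]c1c(Br)c(Br)c(Br)cc1Oc1c(Br)cc(Br)cc1C1OCCO1 | intermediate
13 | 4-bromobenzyne (4-bromo-1,2-didehydrobenzene) | BrC1=CC#CC=C1 | intermediate
14 | potassium 5-bromo-2-{2,3,4-tribromo-6-[2,4-dibromo-6-(1,3-dioxolan-2-yl)phenoxy]phenoxy}benzenide | [K+].[c-]1cc(Br)ccc1Oc1c(Br)c(Br)c(Br)cc1Oc1c(Br)cc(Br)cc1C1OCCO1 | intermediate
15 | 2-{3,5-dibromo-2-[3,4,5-tribromo-2-(4-bromo-2-iodophenoxy)phenoxy]phenyl}-1,3-dioxolane | O1CCOC1c2cc(Br)cc(Br)c2Oc2cc(Br)c(Br)c(Br)c2Oc2ccc(Br)cc2I | intermediate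
16 | 3,5-dibromo-2-[3,4,5-tribromo-2-(4-bromo-2-iodophenoxy)phenoxy]benzaldehyde | O=Cc1cc(Br)cc(Br)c1Oc1cc(Br)c(Br)c(Br)c1Oc1ccc(Br)cc1I | intermediate
17 | 3,5-dibromo-2-[3,4,5-tribromo-2-(4-bromo-2-iodophenoxy)phenoxy]phenyl formate | O=COc1cc(Br)cc(Br)c1Oc1cc(Br)c(Br)c(Br)c1Oc1ccc(Br)cc1I | intermediate
18 | 3,5-dibromo-2-[3,4,5-tribromo-2-(4-bromo-2-iodophenoxy)phenoxy]phenol | Oc1cc(Br)cc(Br)c1Oc1cc(Br)c(Br)c(Br)c1Oc1ccc(Br)cc1I | intermediate
19 | pyridinium 3,5-dibromo-2-[3,4,5-tribromo-2-(4-bromo-2-iodophenoxy)phenoxy]phenyl sulfate | [O-]S(=O)(=O)Oc1cc(Br)cc(Br)c1Oc1cc(Br)c(Br)c(Br)c1Oc1ccc(Br)cc1I.c1cc[nH+]cc1 | intermediate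
20 | 3,5-dibromo-2-[3,4,5-tribromo-2-(4-bromo-2-iodophenoxy)phenoxy]phenyl hydrogen sulfate (bromoiesol B sulfate) | O=S(=O)(O)Oc1cc(Br)cc(Br)c1Oc1cc(Br)c(Br)c(Br)c1Oc1ccc(Br)cc1I | target

**Step count**
Total: 9 steps. Longest linear sequence: 7 steps (1, 2, 3, 6, 7, 8, 9); the aryne precursor branch (steps 4, 5) joins at step 6.

**Steps most likely to fail**

Step 6. The aryl anion may be protonated instead of iodinated. Addition across the unsymmetrical aryne may be poorly regioselective, and the two bromo-iodo isomers may co-elute. The phenoxide may also be consumed by the perfluoroalkene released from the iodine donor. The fallback uses known chemistry with fixed regiochemistry; it sets out from 5 and returns at 16. Phenol 5 is arylated by SNAr with 4-bromo-1-fluoro-2-nitrobenzene (K2CO3, DMF, 80 °C) to give 2-{3,5-dibromo-2-[3,4,5-tribromo-2-(4-bromo-2-nitrophenoxy)phenoxy]phenyl}-1,3-dioxolane F1. The nitro group is reduced with iron powder and ammonium chloride in aqueous ethanol to 5-bromo-2-{2,3,4-tribromo-6-[2,4-dibromo-6-(1,3-dioxolan-2-yl)phenoxy]phenoxy}aniline F2. Diazotisation with sodium nitrite in aqueous sulfuric acid/acetic acid at 0 °C, which also hydrolyses the dioxolane, gives 5-bromo-2-[2,3,4-tribromo-6-(2,4-dibromo-6-formylphenoxy)phenoxy]benzenediazonium hydrogensulfate F3, and potassium iodide converts it into aldehyde 16.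

Step 8. Hydride migration may outrun aryl migration in the Criegee adduct of this electron-poor benzaldehyde and lead to the benzoic acid, and the peracid may oxidise at iodine. The fallback replaces the hydride competitor by a methyl group, which migrates far less readily than aryl; it sets out from 16 and returns at 18. Methylmagnesium bromide (THF, −78 °C) adds to the aldehyde to give racemic 1-{3,5-dibromo-2-[3,4,5-tribromo-2-(4-bromo-2-iodophenoxy)phenoxy]phenyl}ethan-1-ol F4. Dess–Martin periodinane oxidises it to 1-{3,5-dibromo-2-[3,4,5-tribromo-2-(4-bromo-2-iodophenoxy)phenoxy]phenyl}ethan-1-one F5. Baeyer–Villiger oxidation (mCPBA, trifluoroacetic acid, CH2Cl2, reductive sulfite work-up) gives 3,5-dibromo-2-[3,4,5-tribromo-2-(4-bromo-2-iodophenoxy)phenoxy]phenyl acetate F6, and potassium carbonate in methanol releases phenol 18.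

Step 9. O-Sulfonation of the hindered, acidic phenol may stay incomplete, and the sulfate may be lost again during acidification and concentration. The fallback forms the S–O bond irreversibly as a protected sulfate diester; it sets out from 18 and returns at 20. The sodium phenoxide of 18 (NaHMDS, THF, −78 °C) is treated with isobutyl chlorosulfate to give 3,5-dibromo-2-[3,4,5-tribromo-2-(4-bromo-2-iodophenoxy)phenoxy]phenyl 2-methylpropyl sulfate F7, which can be chromatographed. Sodium iodide in acetone at 55 °C removes the isobutyl group to give sodium 3,5-dibromo-2-[3,4,5-tribromo-2-(4-bromo-2-iodophenoxy)phenoxy]phenyl sulfate F8, and cation exchange on the acid resin in the cold gives 20.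

**Further compounds**
F1 | step 6 | 2-{3,5-dibromo-2-[3,4,5-tribromo-2-(4-bromo-2-nitrophenoxy)phenoxy]phenyl}-1,3-dioxolane | O1CCOC1c2cc(Br)cc(Br)c2Oc2cc(Br)c(Br)c(Br)c2Oc2ccc(Br)cc2[N+](=O)[O-]
F2 | step 6 | 5-bromo-2-{2,3,4-tribromo-6-[2,4-dibromo-6-(1,3-dioxolan-2-yl)phenoxy]phenoxy}aniline | O1CCOC1c2cc(Br)cc(Br)c2Oc2cc(Br)c(Br)c(Br)c2Oc2ccc(Br)cc2N
F3 | step 6 | 5-bromo-2-[2,3,4-tribromo-6-(2,4-dibromo-6-formylphenoxy)phenoxy]benzenediazonium hydrogensulfate | O=Cc1cc(Br)cc(Br)c1Oc1cc(Br)c(Br)c(Br)c1Oc1ccc(Br)cc1[N+]#N.OS(=O)(=O)[O-]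
F4 | step 8 | 1-{3,5-dibromo-2-[3,4,5-tribromo-2-(4-bromo-2-iodophenoxy)phenoxy]phenyl}ethan-1-ol (racemic) | CC(O)c1cc(Br)cc(Br)c1Oc1cc(Br)c(Br)c(Br)c1Oc1ccc(Br)cc1I
F5 | step 8 | 1-{3,5-dibromo-2-[3,4,5-tribromo-2-(4-bromo-2-iodophenoxy)phenoxy]phenyl}ethan-1-one | CC(=O)c1cc(Br)cc(Br)c1Oc1cc(Br)c(Br)c(Br)c1Oc1ccc(Br)cc1I
F6 | step 8 | 3,5-dibromo-2-[3,4,5-tribromo-2-(4-bromo-2-iodophenoxy)phenoxy]phenyl acetate | CC(=O)Oc1cc(Br)cc(Br)c1Oc1cc(Br)c(Br)c(Br)c1Oc1ccc(Br)cc1I
F7 | step 9 | 3,5-dibromo-2-[3,4,5-tribromo-2-(4-bromo-2-iodophenoxy)phenoxy]phenyl 2-methylpropyl sulfate | CC(C)COS(=O)(=O)Oc1cc(Br)cc(Br)c1Oc1cc(Br)c(Br)c(Br)c1Oc1ccc(Br)cc1I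
F8 | step 9 | sodium 3,5-dibromo-2-[3,4,5-tribromo-2-(4-bromo-2-iodophenoxy)phenoxy]phenyl sulfate | [Na+].[O-]S(=O)(=O)Oc1cc(Br)cc(Br)c1Oc1cc(Br)c(Br)c(Br)c1Oc1ccc(Br)cc1I
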